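The pitfall at this bench was to read 1.80 equivalents of partner as plenty: partner has a half-life of 0.32 d by decomposition, shorter than the 3.1 d for intermediate by coupling.

    starting material → intermediate (k1 = 0.0015 min⁻¹)
    partner + intermediate → product (k2 = 3.4 × 10⁻⁴ L mol⁻¹ min⁻¹)
    partner → decomposed reagent (k3 = 0.0015 min⁻¹)

common to all: time 20 d

| charge | starting material | partner | remark |
|---|---|---|---|
| eta | 0.25 M (fed, over 10 h) | 0.450 M | all else is in the flask from the start; the feed brings no volume worth counting |
| gamma | 0.25 M | 0.450 M | everything together at the start |
| delta | 0.25 M (fed, over 4.0 d) | 0.450 M | all else is in the flask from the start; the feed brings no volume worth counting |
| beta | 0.25 M | 0.450 M (fed, over 4.0 d) | all else is in the flask from the start; the feed brings no volume worth counting |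

- the flask that comes out highest in amount of product, in percent of the starting material charged, or "all alike" when all lie within 1.5 percentage points (eta / gamma / delta / beta / all alike)
- product at the end, in percent of the starting material charged, eta
- product at the end, in percent of the starting material charged, gamma
- product at the end, in percent of the starting material charged, delta
- product at the end, in percent of the starting material charged, beta

I left this note for whoever took over. In each flask, starting material turns into intermediate while partner decomposes, and product forms where partner meets intermediate. Partner summed over its whole life comes to its charge times its lifetime of 11.1 h. I therefore defined the coupling budget as the fraction of the charge that would couple if all of it stood as intermediate throughout: 0.102. Product is that budget times the average fraction standing as intermediate while partner lives.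

Starting material and partner decay with one constant, and the integral gives an average fraction of 0.500 for gamma, so product of 5.10%. A feed of starting material multiplies this by one minus exp(−x), over x, where x is feed time over partner's lifetime. That gave 3.36% for eta and 0.590% for delta. For beta, I reckoned the budget less a share of 0.5 over x, with x now feed time over starting material's lifetime, 9.61%. Expect mostly intermediate in the flask. Don't shorten beta's partner feed: its 4.0 d runs longer than starting material's lifetime of 11.1 h, so partner fed late in it meets intermediate already formed.

The forecast chose beta: eta 3.3%, gamma 4.9%, delta 0.58%, beta 9.2%, reasoning that “its total exposure is worth only about 10% conversion”. Its beta is lower than mine.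

The simulation put beta highest: eta 3.15%, gamma 4.72%, delta 0.571%, beta 8.72%. Beta stood 4 percentage points above gamma, and the forecast held. As fractions of the budget 0.102, beta's product was 0.855 and gamma's 0.463. The neighbouring flask was delta with 0.10 M of starting material, which made 4.50 equiv of partner. The budget contains no charge of starting material, so my reckoning stayed at 0.590%. That neighbour ended with 0% of its partner left and gave 0.576% product.

The constants were chosen freely; the rest is arithmetic.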